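## Structural features

The target is a 1-aryltetralin (2,7'-cyclolignan). Ring A (C1–C6) is a pentasubstituted benzene with 3-OMe, 4-OH and 5-OMe; ring B is the carbocycle C1–C2–C7'–C8'–C8–C7 fused to it; a 4-hydroxy-3-methoxyphenyl ring hangs on C7'. Ring B carries three contiguous stereocentres, C7' (diaryl methine), C8' and C8 (each CH–CH3), followed by the C7 methylene. The C7' aryl is trans to the C8' methyl and the two methyls are cis. Neither methyl-bearing carbon has a heteroatom or carbonyl handle, and the cis 8,8' pair is the less stable arrangement, so it cannot be reached by equilibration. Ring A is a syringyl unit: before ring closure C2 and C6 are equivalent and each is activated by an ortho and a para methoxy group, so closure onto it is regiochemically unambiguous but places 3-OMe peri to the C7' aryl. Fragile points are the two free phenols (oxidation to quinone methides), C8 and C8' whenever C7 or C7' is a carbonyl (epimerisation), and a C7' cation, which can lose the C8' proton. The real difficulty is absolute control of the cis C8/C8' pair and its relay to C7'. The key step exploits the chain C7–C8–C8'–C7': with its cis methyls it is a meso-2,3-dimethylsuccinyl unit whose two end carbons are both benzylic in the target, so both can be the carbonyls of one meso anhydride, and choosing between them fixes both stereocentres. In one sentence: ligand-controlled rhodium-catalysed arylzinc opening of meso-2,3-dimethylsuccinic anhydride.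

## Logic of the disconnections

17 to 16: the O–CH2Ph bond on the pendant ring is cut. The 4'-OH must be masked while C7' is built with an aryllithium, and benzyl leaves under neutral conditions that cannot touch the three stereocentres. The gain is small. The demand is that the last hydrogenolysis spares the doubly benzylic C7' centre.

16 to 15: the C2–C7' bond is cut, which opens ring B. C7' is stabilised as a cation by the pendant ring, and C2 of ring A is the natural nucleophilic position. The ring and the C7' stereocentre disappear, leaving an open chain with only C8 and C8'. The demand is that the forward closure sets C7' trans to the C8' methyl by relay from the existing centres, and that the cation cyclises faster than it loses the C8' proton.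

15 to 14 to 10 + 11: the C7'–H bond is cut (carbinol back to ketone), then the C7'–C1' acyl–aryl bond. This brings C7' to the acid oxidation level, which is what a succinyl unit provides. The pendant ring is split off as 11, and 10 is a simple acid. The demand is ketone formation without epimerisation at C8'.

10 to 7: oxygen is put back on C7 (C=O) and benzyl on the 4-oxygen. C7 thereby becomes the second carbonyl of the succinyl unit. The demand is that the forward hydrogenolysis removes the ketone oxygen without epimerising C8; once done, C8 can no longer epimerise.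

7 to 2 + 4 (key): the C7–C1 acyl–aryl bond is cut and the C7 carbonyl is rejoined to the C7' carboxylate oxygen. Both stereocentres are already present, with the right relative configuration, in the achiral meso compound 4. The gain is two stereocentres traced back to no chiral information at all, plus a convergent junction of ring A with the C4 unit. The demand is that a chiral catalyst selects one of two enantiotopic carbonyls, delivers the aryl group once, and does so without enolisation.

4 to 3 and 2 to 1: two C–H bonds on one face of 3 are cut (syn hydrogenation of a flat ring guarantees cis methyls), and the O–benzyl bond of 2. Both lead to commercial materials.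

## Other disconnections considered

Alternative 1: This is the first idea. Cut C2–C7' by Friedel–Crafts closure and build the chain with a stoichiometric auxiliary. Alkylation of a propionyl oxazolidinone with the ring-A benzyl bromide would give imide A1 (C8 set). C8' and C7' would then be added in a second stereocontrolled event to reach the dibenzyl diarylbutanol A2, which is cyclised. The two methyl-bearing centres are set in two separate operations with stoichiometric chirality, and the anti relation rests on the second one. Auxiliary removal and redox adjustments make the sequence clearly longer. The ring closure is the same as in the chosen plan, so nothing is gained there.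

Alternative 2: Cut C7'–C8' and C7–C8 together. A Diels–Alder reaction of the α-aryl o-quinodimethane A3 with maleic anhydride would give adduct A4, closing ring B and creating all three centres at once. With the aryl group outward in A3 and endo approach, the C7' aryl ends cis to the C8' substituent (all-cis A4). The target has it trans, and no handle remains to invert a centre later. A4 would also be racemic, and its two carbonyls would have to be reduced to methyl groups in several further operations.

Alternative 3: Use a temporary oxygen bridge between C7 and C7'. Cycloaddition of aryne A5 with 3,4-dimethylfuran would give A6, and hydrogenation from the exo face would give A7 with cis endo methyls. Acid-mediated opening of the bridge at C7' with 2-methoxyphenol, anti to the C8' methyl, followed by removal of the C7 oxygen, would finish the skeleton by relay alone. However, A6 is chiral only because ring A is unsymmetrically substituted (3-OMe against 6-H). It therefore forms as a racemate and has no mirror plane for a catalyst to exploit, so a resolution would be needed. The two bridgehead C–O bonds would also have to be told apart. The chosen plan has a true meso intermediate.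

Key step: step 3

Assumptions and remarks:
- The sense of induction of Rh/t-Bu-PHOX on 4 is not predicted here. The ligand enantiomer is chosen so that aryl is delivered to the carbonyl next to the (S)-carbon of 4; (S)-t-Bu-PHOX is written, and its commercial antipode is used if the sense is opposite.
- Salts formed by simple deprotonation (phenoxide, carboxylate) are treated as the same compound and are not numbered separately.
- 1, 3 and 11 are taken as commercial.

## Steps

Step 1
Reactants: 1 4-bromo-2,6-dimethoxyphenol
Product: 2 2-(benzyloxy)-5-bromo-1,3-dimethoxybenzene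
Conditions: BnBr, K2CO3, DMF, rt
Reagents that add atoms: benzyl bromide, BrCc1ccccc1
Why: Williamson etherification (SN2 on benzyl bromide); the benzyl group masks the acidic OH during bromine–lithium exchange and is removed without an extra step in step 4.

Step 2
Reactants: 3 2,3-dimethylmaleic anhydride
Product: 4 (3R,4S)-3,4-dimethyloxolane-2,5-dione (meso, cis)
Conditions: H2 (4 atm), 10% Pd/C, EtOAc, rt
Reagents that add atoms: none
Why: Heterogeneous catalytic hydrogenation; syn delivery of both hydrogens to one face of the planar ring alkene should give only the cis (meso) anhydride.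

Step 3
Reactants: 2 2-(benzyloxy)-5-bromo-1,3-dimethoxybenzene, 4 (3R,4S)-3,4-dimethyloxolane-2,5-dione
Product: 7 (2R,3S)-4-[4-(benzyloxy)-3,5-dimethoxyphenyl]-2,3-dimethyl-4-oxobutanoic acid, via aryllithium 5 (not isolated), via arylzinc triflate 6 (not isolated)
Conditions: 2, n-BuLi, THF, −78 °C; Zn(OTf)2, −78 °C → rt; then 4, [Rh(cod)Cl]2 (4 mol %), (S)-t-Bu-PHOX (8 mol %), DMF/THF, 50 °C; 1 M HCl work-up
Reagents that add atoms: none
Why: Rh-catalysed enantioselective acyl cross-coupling (desymmetrising arylation of a meso cyclic anhydride by an arylzinc), preceded by routine bromine–lithium exchange (2 → 5) and transmetalation to zinc (5 → 6). The Rh(I)–P,N complex inserts into one of the two enantiotopic C(acyl)–O bonds of 4 (oxidative addition, the enantio-determining event), the aryl group passes from 6 to the acyl–Rh(III) carboxylate, and reductive elimination releases the aryl ketone as its zinc carboxylate, protonated on work-up. The step closes no ring: it opens the anhydride ring, whose only role was to hold the two methyl groups cis, and forms the C7–C1 bond. No new stereogenic carbon is created; C8 and C8' already exist in 4 and become an enantiomerically defined pair because the catalyst attacks the carbonyl next to the (S)-carbon, so the chiral ligand on rhodium controls both. The step needs enantiotopic-group selectivity (ligand), single addition (an arylzinc does not add to the ketone or carboxylate formed) and retention at both α-carbons (no base able to enolise the ketone is present). The electron-rich, ortho-unsubstituted aryl group should transmetalate readily, and its trioxygenated pattern is of the type for which this reaction class is known.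

Step 4
Reactants: 7 (2R,3S)-4-[4-(benzyloxy)-3,5-dimethoxyphenyl]-2,3-dimethyl-4-oxobutanoic acid
Product: 10 (2R,3R)-4-(4-hydroxy-3,5-dimethoxyphenyl)-2,3-dimethylbutanoic acid, via phenolic keto acid 8 (not isolated), via benzylic alcohol 9 (not isolated)
Conditions: H2 (3 atm), 10% Pd/C, AcOH, HClO4 (cat.), rt
Reagents that add atoms: none
Why: Pd-catalysed hydrogenolysis: fast O-debenzylation (8), then aryl ketone to benzylic alcohol (9) and benzylic C–O cleavage, helped by the electron-rich ring and acid; no stereocentre is touched, and C8 loses its only neighbouring carbonyl (the descriptor changes from S to R by priority only).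

Step 5
Reactants: 10 (2R,3R)-4-(4-hydroxy-3,5-dimethoxyphenyl)-2,3-dimethylbutanoic acid, 11 1-(benzyloxy)-4-bromo-2-methoxybenzene
Product: 14 (2R,3R)-1-[4-(benzyloxy)-3-methoxyphenyl]-4-(4-hydroxy-3,5-dimethoxyphenyl)-2,3-dimethylbutan-1-one, via aryllithium 12 (not isolated), via trilithium gem-diolate 13 (not isolated)
Conditions: 11, n-BuLi, THF, −78 °C (gives 12, 1.5 equiv); 10, n-BuLi (2.0 equiv), THF, −78 °C (dilithium salt); combine, −78 → 0 °C; inverse quench into cold 1 M HCl
Reagents that add atoms: none
Why: Ketone synthesis by organolithium addition to a lithium carboxylate; adduct 13 is stable in the flask and collapses to the ketone only on acidic quench, so a second addition should not occur, and the ketone never meets base, which protects C8'.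

Step 6
Reactants: 14 (2R,3R)-1-[4-(benzyloxy)-3-methoxyphenyl]-4-(4-hydroxy-3,5-dimethoxyphenyl)-2,3-dimethylbutan-1-one
Product: 15 (1RS,2R,3R)-1-[4-(benzyloxy)-3-methoxyphenyl]-4-(4-hydroxy-3,5-dimethoxyphenyl)-2,3-dimethylbutan-1-ol
Conditions: NaBH4, MeOH/THF, 0 °C
Reagents that add atoms: none
Why: Borohydride reduction of the aryl ketone; the C7' carbinol may form as an epimer mixture, which is of no consequence because both epimers ionise to the same cation in step 7, and 0 °C limits enolisation towards C8'.

Step 7
Reactants: 15 (1RS,2R,3R)-1-[4-(benzyloxy)-3-methoxyphenyl]-4-(4-hydroxy-3,5-dimethoxyphenyl)-2,3-dimethylbutan-1-ol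
Product: 16 (6R,7R,8R)-8-[4-(benzyloxy)-3-methoxyphenyl]-1,3-dimethoxy-6,7-dimethyl-5,6,7,8-tetrahydronaphthalen-2-ol
Conditions: TFA (5 equiv), CH2Cl2 (0.02 M), −20 → 0 °C
Reagents that add atoms: none
Why: Intramolecular Friedel–Crafts alkylation: the p-benzyloxybenzylic C7' cation is attacked by C2 of ring A (ortho and para to OMe; C2 and C6 equivalent, so one regioisomer) to close the six-membered ring. C7' is set by substrate control: the peri 3-OMe forces the C7' aryl pseudoaxial, where it is anti to the C8' methyl in the trans closure but 1,3-diaxial to the C8 methyl in the all-cis alternative, so the 7',8'-trans (7'R) product should prevail.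

Step 8
Reactants: 16 (6R,7R,8R)-8-[4-(benzyloxy)-3-methoxyphenyl]-1,3-dimethoxy-6,7-dimethyl-5,6,7,8-tetrahydronaphthalen-2-ol
Product: 17 (6R,7R,8R)-8-(4-hydroxy-3-methoxyphenyl)-1,3-dimethoxy-6,7-dimethyl-5,6,7,8-tetrahydronaphthalen-2-ol, i.e. (−)-(7'R,8R,8'R)-4,4'-dihydroxy-3,3',5-trimethoxy-2,7'-cyclolignan
Conditions: H2 (1 atm), 10% Pd/C, EtOAc/MeOH, rt
Reagents that add atoms: none
Why: Hydrogenolysis of the aryl benzyl ether under neutral conditions; none of the three stereocentres is epimerisable and the C7'–aryl bonds are C–C bonds that are not cleaved.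

## Compound list

1 | 4-bromo-2,6-dimethoxyphenol | COc1cc(Br)cc(OC)c1O | starting material
2 | 2-(benzyloxy)-5-bromo-1,3-dimethoxybenzene | COc1cc(Br)cc(OC)c1OCc1ccccc1 | intermediate
3 | 2,3-dimethylmaleic anhydride (3,4-dimethylfuran-2,5-dione) | CC1=C(C)C(=O)OC1=O | starting material
4 | (3R,4S)-3,4-dimethyloxolane-2,5-dione (meso-cis-2,3-dimethylsuccinic anhydride) | C[C@H]1C(=O)OC(=O)[C@H]1C | intermediate
5 | [4-(benzyloxy)-3,5-dimethoxyphenyl]lithium | [Li]c1cc(OC)c(OCc2ccccc2)c(OC)c1 | intermediate (not isolated)
6 | [4-(benzyloxy)-3,5-dimethoxyphenyl]zinc trifluoromethanesulfonate | FC(F)(F)S(=O)(=O)O[Zn]c1cc(OC)c(OCc2ccccc2)c(OC)c1 | intermediate (not isolated)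
7 | (2R,3S)-4-[4-(benzyloxy)-3,5-dimethoxyphenyl]-2,3-dimethyl-4-oxobutanoic acid | COc1cc(cc(OC)c1OCc1ccccc1)C(=O)[C@@H](C)[C@H](C(=O)O)C | intermediate
8 | (2R,3S)-4-(4-hydroxy-3,5-dimethoxyphenyl)-2,3-dimethyl-4-oxobutanoic acid | COc1cc(cc(OC)c1O)C(=O)[C@@H](C)[C@H](C(=O)O)C | intermediate (not isolated)
9 | (2R,3S,4RS)-4-hydroxy-4-(4-hydroxy-3,5-dimethoxyphenyl)-2,3-dimethylbutanoic acid | COc1cc(cc(OC)c1O)C(O)[C@@H](C)[C@H](C(=O)O)C | intermediate (not isolated)
10 | (2R,3R)-4-(4-hydroxy-3,5-dimethoxyphenyl)-2,3-dimethylbutanoic acid | COc1cc(C[C@@H](C)[C@H](C(=O)O)C)cc(OC)c1O | intermediate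
11 | 1-(benzyloxy)-4-bromo-2-methoxybenzene | COc1cc(Br)ccc1OCc1ccccc1 | starting material
12 | [4-(benzyloxy)-3-methoxyphenyl]lithium | [Li]c1ccc(OCc2ccccc2)c(OC)c1 | intermediate (not isolated)
13 | trilithium salt of (2R,3R)-1-[4-(benzyloxy)-3-methoxyphenyl]-4-(4-hydroxy-3,5-dimethoxyphenyl)-2,3-dimethylbutane-1,1-diol | COc1cc(C[C@@H](C)[C@H](C(O[Li])(O[Li])c2ccc(OCc3ccccc3)c(OC)c2)C)cc(OC)c1O[Li] | intermediate (not isolated)
14 | (2R,3R)-1-[4-(benzyloxy)-3-methoxyphenyl]-4-(4-hydroxy-3,5-dimethoxyphenyl)-2,3-dimethylbutan-1-one | COc1cc(C[C@@H](C)[C@H](C(=O)c2ccc(OCc3ccccc3)c(OC)c2)C)cc(OC)c1O | intermediate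
15 | (1RS,2R,3R)-1-[4-(benzyloxy)-3-methoxyphenyl]-4-(4-hydroxy-3,5-dimethoxyphenyl)-2,3-dimethylbutan-1-ol | COc1cc(C[C@@H](C)[C@H](C(O)c2ccc(OCc3ccccc3)c(OC)c2)C)cc(OC)c1O | intermediate
16 | (6R,7R,8R)-8-[4-(benzyloxy)-3-methoxyphenyl]-1,3-dimethoxy-6,7-dimethyl-5,6,7,8-tetrahydronaphthalen-2-ol | COc1cc([C@@H]2c3c(cc(OC)c(O)c3OC)C[C@@H](C)[C@H]2C)ccc1OCc1ccccc1 | intermediate
17 | (6R,7R,8R)-8-(4-hydroxy-3-methoxyphenyl)-1,3-dimethoxy-6,7-dimethyl-5,6,7,8-tetrahydronaphthalen-2-ol, i.e. (7'R,8R,8'R)-4,4'-dihydroxy-3,3',5-trimethoxy-2,7'-cyclolignan | COc1cc([C@@H]2c3c(cc(OC)c(O)c3OC)C[C@@H](C)[C@H]2C)ccc1O | target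

## Step count and least certain steps

Total: 8 steps. Longest linear sequence: 7 steps (1 or 2, then 3 to 8).

Step 3 (key). Most likely failure: incomplete discrimination of the two enantiotopic carbonyls, giving lower enantiomeric purity than the target needs, or slow aryl transfer from zinc giving low conversion. A moderate shortfall in enantiopurity could be corrected by crystallising 7 or 10 as a salt with a chiral amine. Fallback, setting out from 4 and coming back at 10: alkaloid-mediated methanolysis of 4 (quinidine or quinine, whichever gives the required enantiomer; MeOH, toluene, −55 °C) to (2S,3R)-4-methoxy-2,3-dimethyl-4-oxobutanoic acid F1. Oxalyl chloride and catalytic DMF then give methyl (2R,3S)-4-chloro-2,3-dimethyl-4-oxobutanoate F2. Pd-catalysed Negishi acylation with 6 gives methyl (2R,3S)-4-[4-(benzyloxy)-3,5-dimethoxyphenyl]-2,3-dimethyl-4-oxobutanoate F3. Hydrogenolysis as in step 4 gives methyl (2R,3R)-4-(4-hydroxy-3,5-dimethoxyphenyl)-2,3-dimethylbutanoate F4, and LiOH in aqueous THF returns 10.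

Step 4. Most likely failure: acid-promoted enolisation of the aryl ketone before it is reduced, which would epimerise C8, or stalling at the benzylic alcohol stage. Fallback, from 7 back to 10: NaBH4 at 0 °C followed by acidification to the lactone (3R,4S,5RS)-5-[4-(benzyloxy)-3,5-dimethoxyphenyl]-3,4-dimethyloxolan-2-one F5. Neutral hydrogenolysis (H2, Pd(OH)2/C, EtOH/EtOAc) then cleaves the benzylic lactone C–O bond and the benzyl ether together, so the ketone never meets acid.

Step 5. Most likely failure: slow addition to the poorly soluble dilithium salt, with competing deprotonation at C8' and loss of configuration there. Fallback, from 10 back to 14: thioesterification (EtSH, EDC, DMAP) to S-ethyl (2R,3R)-4-(4-hydroxy-3,5-dimethoxyphenyl)-2,3-dimethylbutanethioate F6. A Liebeskind–Srogl coupling with commercial [4-(benzyloxy)-3-methoxyphenyl]boronic acid (Pd2(dba)3, tri-2-furylphosphine, CuTC, THF, 50 °C) then gives 14 under neutral conditions.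

Step 7. Most likely failure: loss of the C8' proton from the cation before ring closure (alkene formation and re-protonation would scramble C8' towards the trans-dimethyl series), or lower trans selectivity at C7' than argued. Fallback, from 14 directly to 17: neutral debenzylation (H2, Pd/C, EtOAc, rt) to (2R,3R)-1-(4-hydroxy-3-methoxyphenyl)-4-(4-hydroxy-3,5-dimethoxyphenyl)-2,3-dimethylbutan-1-one F7. NaBH4 gives (1RS,2R,3R)-1-(4-hydroxy-3-methoxyphenyl)-4-(4-hydroxy-3,5-dimethoxyphenyl)-2,3-dimethylbutan-1-ol F8. Cyclisation of F8 through its p-quinone methide (catalytic weak acid in hexafluoroisopropanol, rt) is a vinylogous conjugate addition of ring A that avoids a long-lived free cation.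

## Further compounds

F1 | step 3 | (2S,3R)-4-methoxy-2,3-dimethyl-4-oxobutanoic acid | OC(=O)[C@@H](C)[C@H](C(=O)OC)C
F2 | step 3 | methyl (2R,3S)-4-chloro-2,3-dimethyl-4-oxobutanoate | ClC(=O)[C@@H](C)[C@H](C(=O)OC)C
F3 | step 3 | methyl (2R,3S)-4-[4-(benzyloxy)-3,5-dimethoxyphenyl]-2,3-dimethyl-4-oxobutanoate | COc1cc(cc(OC)c1OCc1ccccc1)C(=O)[C@@H](C)[C@H](C(=O)OC)C
F4 | step 3 | methyl (2R,3R)-4-(4-hydroxy-3,5-dimethoxyphenyl)-2,3-dimethylbutanoate | COc1cc(C[C@@H](C)[C@H](C(=O)OC)C)cc(OC)c1O
F5 | step 4 | (3R,4S,5RS)-5-[4-(benzyloxy)-3,5-dimethoxyphenyl]-3,4-dimethyloxolan-2-one | COc1cc(cc(OC)c1OCc1ccccc1)C1OC(=O)[C@H](C)[C@@H]1C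
F6 | step 5 | S-ethyl (2R,3R)-4-(4-hydroxy-3,5-dimethoxyphenyl)-2,3-dimethylbutanethioate | COc1cc(C[C@@H](C)[C@H](C(=O)SCC)C)cc(OC)c1O
F7 | step 7 | (2R,3R)-1-(4-hydroxy-3-methoxyphenyl)-4-(4-hydroxy-3,5-dimethoxyphenyl)-2,3-dimethylbutan-1-one | COc1cc(C[C@@H](C)[C@H](C(=O)c2ccc(O)c(OC)c2)C)cc(OC)c1O
F8 | step 7 | (1RS,2R,3R)-1-(4-hydroxy-3-methoxyphenyl)-4-(4-hydroxy-3,5-dimethoxyphenyl)-2,3-dimethylbutan-1-ol | COc1cc(C[C@@H](C)[C@H](C(O)c2ccc(O)c(OC)c2)C)cc(OC)c1O
A1 | alternative 1 | (S)-4-benzyl-3-[(R)-3-(4-(benzyloxy)-3,5-dimethoxyphenyl)-2-methylpropanoyl]oxazolidin-2-one | COc1cc(C[C@@H](C)C(=O)N2[C@@H](Cc3ccccc3)COC2=O)cc(OC)c1OCc1ccccc1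
A2 | alternative 1 | (1RS,2R,3R)-1-[4-(benzyloxy)-3-methoxyphenyl]-4-[4-(benzyloxy)-3,5-dimethoxyphenyl]-2,3-dimethylbutan-1-ol | COc1cc(C[C@@H](C)[C@H](C(O)c2ccc(OCc3ccccc3)c(OC)c2)C)cc(OC)c1OCc1ccccc1
A3 | alternative 2 | 2-(benzyloxy)-6-[4-(benzyloxy)-3-methoxybenzylidene]-1,3-dimethoxy-5-methylidenecyclohexa-1,3-diene (aryl outward) | C=C1C=C(OC)C(OCc2ccccc2)=C(OC)/C1=C\c1ccc(OCc2ccccc2)c(OC)c1
A4 | alternative 2 | all-cis 6-(benzyloxy)-4-[4-(benzyloxy)-3-methoxyphenyl]-5,7-dimethoxy-3a,4,9,9a-tetrahydronaphtho[2,3-c]furan-1,3-dione (racemic, relative configuration shown) | COc1cc([C@@H]2c3c(cc(OC)c(OCc5ccccc5)c3OC)C[C@@H]4C(=O)OC(=O)[C@H]24)ccc1OCc1ccccc1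
A5 | alternative 3 | 4-(benzyloxy)-3,5-dimethoxy-1,2-didehydrobenzene (aryne) | COC1=C(OCc2ccccc2)C(OC)=CC#C1
A6 | alternative 3 | 6-(benzyloxy)-5,7-dimethoxy-2,3-dimethyl-1,4-dihydro-1,4-epoxynaphthalene (racemic, one enantiomer shown) | COc1cc2[C@@H]3O[C@@H](C(C)=C3C)c2c(OC)c1OCc1ccccc1
A7 | alternative 3 | 6-(benzyloxy)-5,7-dimethoxy-2,3-dimethyl-1,2,3,4-tetrahydro-1,4-epoxynaphthalene, methyls cis and endo (racemic, relative configuration shown) | COc1cc2[C@@H]3O[C@@H]([C@H](C)[C@@H]3C)c2c(OC)c1OCc1ccccc1
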